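**Retrosynthetic overview**
- Feature: ring A is a 2-alkylphloroglucinol. The C6 chain sits between O5 and O7 and lies para to C8a–O1. A phenol with O5 and O7 benzylated and only the future O1 free therefore has a mirror plane through C6 and C8a. The future C4a and C8 are then the same carbon, and acylation at either gives only the 6-alkyl flavone.
- Late disconnections: the four O-benzyl groups (hydrogenolysis) and one carbinol methyl (MeMgBr on a 3-oxobutyl ketone).
- Key disconnection: C4–C4a, by intramolecular Friedel–Crafts acylation of a (Z)-3-aryloxy-3-arylacrylic acid. Ring C is the only ring built; rings A and B are bought.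
- O1–C2 comes from oxa-Michael addition of the symmetric ketophenol to the ring B arylpropiolate (Corey–Fuchs homologation and carboxylation of benzylated 2,4-dihydroxybenzaldehyde).
- The ketophenol comes from 3,5-bis(benzyloxy)phenol by para-formylation, Wittig olefination and benzyl-sparing alkene hydrogenation.

Key step: step 9

Assumption: step 7 may deliver 12 as a mixture of double-bond isomers. Compounds 12, 13 and 14 are drawn as the Z isomers that cyclise, and any E isomer is carried along because it equilibrates under the acid of step 9. The target has no stereocentre.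

Step 1
Reactants: 1 3,5-bis(benzyloxy)phenol
Product: 3 2,6-bis(benzyloxy)-4-hydroxybenzaldehyde, via aryl iminium chloride 2 (not isolated)
Conditions: POCl3 (1.5 equiv), DMF, 0 °C → rt; then ice-water
Reagents that add atoms: N,N-dimethylformamide CN(C)C=O (formyl carbon, and the Me2N=CH unit of 2); water O (aldehyde oxygen); phosphoryl chloride O=P(Cl)(Cl)Cl (chloride counter-ion of 2 only)
Why: In this Vilsmeier–Haack formylation the chloroiminium ion should attack mainly the carbon para to the free hydroxyl, between the two benzyloxy groups, as established for 3,5-dimethoxyphenol, and the chelated, much less polar ortho-hydroxy isomer can be removed by chromatography or crystallisation.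

Step 2
Reactants: 3 2,6-bis(benzyloxy)-4-hydroxybenzaldehyde; 4 1-(triphenylphosphoranylidene)propan-2-one
Product: 5 (E)-4-[2,6-bis(benzyloxy)-4-hydroxyphenyl]but-3-en-2-one
Conditions: 4 (2 equiv), toluene, reflux
Reagents that add atoms: none
Why: Wittig olefination with a stabilised keto ylide gives the E-enone, and in toluene the weakly basic ylide does not hold the phenol as its unreactive phenoxide, as is known for 4-hydroxybenzaldehydes.

Step 3
Reactants: 5 (E)-4-[2,6-bis(benzyloxy)-4-hydroxyphenyl]but-3-en-2-one
Product: 6 4-[2,6-bis(benzyloxy)-4-hydroxyphenyl]butan-2-one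
Conditions: H2 (1 atm), 10% Pd/C, Ph2S (0.01 equiv), EtOAc, rt
Reagents that add atoms: none
Why: In this chemoselective catalytic hydrogenation the diphenyl sulfide poisons Pd/C enough to stop O-benzyl hydrogenolysis and ketone reduction while the conjugated alkene is still saturated.

Step 4
Reactants: 7 2,4-dihydroxybenzaldehyde
Product: 8 2,4-bis(benzyloxy)benzaldehyde
Conditions: BnBr (2.3 equiv), K2CO3 (2.5 equiv), DMF, 60 °C
Reagents that add atoms: benzyl bromide BrCc1ccccc1
Why: Williamson ether synthesis alkylates both phenols, the hydrogen-bonded 2-OH needing only excess reagent and gentle heating.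

Step 5
Reactants: 8 2,4-bis(benzyloxy)benzaldehyde
Product: 9 2,4-bis(benzyloxy)-1-(2,2-dibromoethenyl)benzene
Conditions: CBr4 (2 equiv), PPh3 (4 equiv), CH2Cl2, 0 °C
Reagents that add atoms: carbon tetrabromide BrC(Br)(Br)Br
Why: In the first stage of the Corey–Fuchs homologation the dibromomethylene ylide made in the flask olefinates the aldehyde in a Wittig reaction that leaves aryl benzyl ethers untouched.

Step 6
Reactants: 9 2,4-bis(benzyloxy)-1-(2,2-dibromoethenyl)benzene
Product: 11 methyl 3-[2,4-bis(benzyloxy)phenyl]prop-2-ynoate, via lithium acetylide 10 (not isolated)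
Conditions: n-BuLi (2.2 equiv), THF, −78 → −20 °C; then ClCO2Me, −78 °C → rt
Reagents that add atoms: methyl chloroformate COC(=O)Cl; n-butyllithium [Li]CCCC (lithium of 10 only)
Why: In the second stage of the Corey–Fuchs homologation, bromine–lithium exchange and a Fritsch–Buttenberg–Wiechell-type loss of LiBr give acetylide 10, which is C-acylated by the chloroformate at temperatures where benzyl ethers are not metalated.

Step 7
Reactants: 6 4-[2,6-bis(benzyloxy)-4-hydroxyphenyl]butan-2-one; 11 methyl 3-[2,4-bis(benzyloxy)phenyl]prop-2-ynoate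
Product: 12 methyl (Z)-3-[3,5-bis(benzyloxy)-4-(3-oxobutyl)phenoxy]-3-[2,4-bis(benzyloxy)phenyl]prop-2-enoate
Conditions: Cs2CO3 (0.3 equiv), DMF, 70 °C
Reagents that add atoms: none
Why: In this base-catalysed oxa-Michael addition the phenoxide attacks the β-carbon of the ynoate and anti protonation places the aryloxy group cis to the ester, carbonate ionising only the phenol because it is far more acidic than the methyl ketone.

Step 8
Reactants: 12 methyl (Z)-3-[3,5-bis(benzyloxy)-4-(3-oxobutyl)phenoxy]-3-[2,4-bis(benzyloxy)phenyl]prop-2-enoate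
Product: 13 (Z)-3-[3,5-bis(benzyloxy)-4-(3-oxobutyl)phenoxy]-3-[2,4-bis(benzyloxy)phenyl]prop-2-enoic acid
Conditions: LiOH·H2O (3 equiv), THF/MeOH/H2O, rt → 40 °C; then 1 M HCl to pH 4, 0 °C
Reagents that add atoms: lithium hydroxide [Li+].[OH-]
Why: Saponification by acyl–oxygen cleavage, as long used on β-aryloxycinnamates, spares the enol-ether C–O bond and the ketone, and cold, mild acidification avoids hydrolysis of the enol ether.

Step 9
Reactants: 13 (Z)-3-[3,5-bis(benzyloxy)-4-(3-oxobutyl)phenoxy]-3-[2,4-bis(benzyloxy)phenyl]prop-2-enoic acid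
Product: 15 5,7-bis(benzyloxy)-2-[2,4-bis(benzyloxy)phenyl]-6-(3-oxobutyl)chromen-4-one, via mixed trifluoroacetic anhydride 14 (not isolated)
Conditions: (CF3CO)2O (2.5 equiv), CH2Cl2 (0.02 M), 0 °C → rt; then aq NaHCO3
Reagents that add atoms: trifluoroacetic anhydride O=C(OC(=O)C(F)(F)F)C(F)(F)F (trifluoroacetyl group of 14 only; no atom of it stays in 15)
Why: The anhydride turns 13 into mixed anhydride 14, whose cinnamoyl carbon (future C4), polarised by the trifluoroacetic acid released, is attacked by the ring CH next to the vinyl ether oxygen (future C4a), and loss of trifluoroacetate and of the proton of the arenium ion gives the pyranone. The closest known reaction type is the intramolecular Friedel–Crafts acylation of β-aryloxycinnamic acids to flavones, together with anhydride-promoted cyclisations of aryloxy acids to chromanones and xanthones. Ring C (O1, C2, C3, C4, C4a, C8a) closes in a 6-exo-trig mode, since the carbonyl that is attacked keeps its C=O outside the new ring, and no stereocentre is formed. A choice between C4a and C8 never arises because the mirror plane of the aryloxy ring makes its two free carbons identical, and each is pushed by three oxygen donors (two ortho, one para), which is why this mild activator should be enough and the benzyl ethers and the ketone should survive. The geometry requirement is met because reversible protonation at the α-carbon of the push–pull alkene interconverts the E and Z isomers and only the Z isomer is drained into product. The E isomer has no outlet of its own, since the only free ortho carbon of ring B (C6') is meta to both of its benzyloxy groups and too poor a nucleophile to give an indenone, and high dilution suppresses intermolecular acylation.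

Step 10
Reactants: 15 5,7-bis(benzyloxy)-2-[2,4-bis(benzyloxy)phenyl]-6-(3-oxobutyl)chromen-4-one
Product: 16 5,7-bis(benzyloxy)-2-[2,4-bis(benzyloxy)phenyl]-6-(3-hydroxy-3-methylbutyl)chromen-4-one
Conditions: MeMgBr (1.2 equiv), THF, −78 → −40 °C; then sat. aq NH4Cl
Reagents that add atoms: methylmagnesium bromide C[Mg]Br
Why: In this Grignard 1,2-addition the open dialkyl ketone is much more electrophilic than C4, a vinylogous ester carbonyl fed by O1, O5 and O7 and screened by the 5-benzyloxy group, so a near-stoichiometric charge at low temperature should be used up in the side chain, and the new carbinol carbon carries two methyl groups and is not stereogenic.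

Step 11
Reactants: 16 5,7-bis(benzyloxy)-2-[2,4-bis(benzyloxy)phenyl]-6-(3-hydroxy-3-methylbutyl)chromen-4-one
Product: 17 2-(2,4-dihydroxyphenyl)-5,7-dihydroxy-6-(3-hydroxy-3-methylbutyl)chromen-4-one (CNP0205133.0)
Conditions: H2 (1 atm), 10% Pd/C, EtOAc/MeOH, rt
Reagents that add atoms: none
Why: Catalytic hydrogenolysis cleaves the four aryl benzyl ethers, while the non-benzylic tertiary alcohol and the C2–C3 bond of the pyranone are not reduced at one atmosphere, and the neutral medium prevents acid-catalysed chroman formation between the carbinol and the neighbouring phenols.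

**Compound list**
1 | 3,5-bis(benzyloxy)phenol | Oc1cc(OCc2ccccc2)cc(OCc2ccccc2)c1 | starting material
2 | [2,6-bis(benzyloxy)-4-hydroxyphenyl]methylidene(dimethyl)ammonium chloride | C[N+](C)=Cc1c(OCc2ccccc2)cc(O)cc1OCc1ccccc1.[Cl-] | intermediate
3 | 2,6-bis(benzyloxy)-4-hydroxybenzaldehyde | O=Cc1c(OCc2ccccc2)cc(O)cc1OCc1ccccc1 | intermediate
4 | 1-(triphenylphosphoranylidene)propan-2-one | CC(=O)C=P(c1ccccc1)(c1ccccc1)c1ccccc1 | starting material
5 | (E)-4-[2,6-bis(benzyloxy)-4-hydroxyphenyl]but-3-en-2-one | CC(=O)/C=C/c1c(OCc2ccccc2)cc(O)cc1OCc1ccccc1 | intermediate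
6 | 4-[2,6-bis(benzyloxy)-4-hydroxyphenyl]butan-2-one | CC(=O)CCc1c(OCc2ccccc2)cc(O)cc1OCc1ccccc1 | intermediate
7 | 2,4-dihydroxybenzaldehyde | O=Cc1ccc(O)cc1O | starting material
8 | 2,4-bis(benzyloxy)benzaldehyde | O=Cc1ccc(OCc2ccccc2)cc1OCc1ccccc1 | intermediate
9 | 2,4-bis(benzyloxy)-1-(2,2-dibromoethenyl)benzene | BrC(Br)=Cc1ccc(OCc2ccccc2)cc1OCc1ccccc1 | intermediate
10 | lithium [2,4-bis(benzyloxy)phenyl]acetylide | [Li]C#Cc1ccc(OCc2ccccc2)cc1OCc1ccccc1 | intermediate
11 | methyl 3-[2,4-bis(benzyloxy)phenyl]prop-2-ynoate | COC(=O)C#Cc1ccc(OCc2ccccc2)cc1OCc1ccccc1 | intermediate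
12 | methyl (Z)-3-[3,5-bis(benzyloxy)-4-(3-oxobutyl)phenoxy]-3-[2,4-bis(benzyloxy)phenyl]prop-2-enoate | COC(=O)/C=C(\Oc1cc(OCc2ccccc2)c(CCC(C)=O)c(OCc2ccccc2)c1)c1ccc(OCc2ccccc2)cc1OCc1ccccc1 | intermediate
13 | (Z)-3-[3,5-bis(benzyloxy)-4-(3-oxobutyl)phenoxy]-3-[2,4-bis(benzyloxy)phenyl]prop-2-enoic acid | OC(=O)/C=C(\Oc1cc(OCc2ccccc2)c(CCC(C)=O)c(OCc2ccccc2)c1)c1ccc(OCc2ccccc2)cc1OCc1ccccc1 | intermediate
14 | (Z)-3-[3,5-bis(benzyloxy)-4-(3-oxobutyl)phenoxy]-3-[2,4-bis(benzyloxy)phenyl]prop-2-enoic trifluoroacetic anhydride | FC(F)(F)C(=O)OC(=O)/C=C(\Oc1cc(OCc2ccccc2)c(CCC(C)=O)c(OCc2ccccc2)c1)c1ccc(OCc2ccccc2)cc1OCc1ccccc1 | intermediate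
15 | 5,7-bis(benzyloxy)-2-[2,4-bis(benzyloxy)phenyl]-6-(3-oxobutyl)chromen-4-one | CC(=O)CCc1c(OCc2ccccc2)cc2oc(-c3ccc(OCc4ccccc4)cc3OCc3ccccc3)cc(=O)c2c1OCc1ccccc1 | intermediate
16 | 5,7-bis(benzyloxy)-2-[2,4-bis(benzyloxy)phenyl]-6-(3-hydroxy-3-methylbutyl)chromen-4-one | CC(C)(O)CCc1c(OCc2ccccc2)cc2oc(-c3ccc(OCc4ccccc4)cc3OCc3ccccc3)cc(=O)c2c1OCc1ccccc1 | intermediate
17 | 2-(2,4-dihydroxyphenyl)-5,7-dihydroxy-6-(3-hydroxy-3-methylbutyl)chromen-4-one | CC(C)(O)CCc1c(O)cc2oc(-c3ccc(O)cc3O)cc(=O)c2c1O | target

Total step count: 11.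
Longest linear sequence: 8 steps (steps 1, 2, 3, 7, 8, 9, 10, 11; the ring B branch through steps 4, 5, 6 is equally long).

**Steps most likely to fail**

**Step 9.**
- What may go wrong: the acid released may strip benzyl groups from the very electron-rich ring A or move them from oxygen to carbon. The α-protonated cation may also lead to protodecarboxylation or hydrolysis of the enol ether. Trifluoroacetylation or intermolecular acylation may outrun ring closure.
- Fallback: it sets out from 6 and 9 and comes back at 15. It keeps the symmetry argument but reverses the bond order, making C4–C4a by palladium-catalysed carbonylation and closing O1–C2 last.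
- Ketophenol 6 is iodinated with N-iodosuccinimide in CH2Cl2 at 0 °C at one of its two equivalent ortho carbons, giving 4-[2,6-bis(benzyloxy)-4-hydroxy-3-iodophenyl]butan-2-one F1.
- Dibromoalkene 9 is taken with n-BuLi to acetylide 10 and quenched with water to give 2,4-bis(benzyloxy)-1-ethynylbenzene F2.
- Carbonylative Sonogashira coupling of F1 with F2 (PdCl2(dppf), CO, Et2NH, heating) should give 1-[2,4-bis(benzyloxy)-6-hydroxy-3-(3-oxobutyl)phenyl]-3-[2,4-bis(benzyloxy)phenyl]prop-2-yn-1-one F3. Under the amine this closes 6-endo-dig in the same flask to 15.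

**Step 7.**
- What may go wrong: the 2,4-dialkoxyaryl group donates into the β-carbon of the ynoate, so conjugate addition may be sluggish. At the temperature then needed, aldol condensation of the methyl ketone and ester exchange with the phenoxide may take over.
- Fallback: it sets out from 11 (with 6) and comes back at 12. It replaces the conjugate addition by a metal-catalysed vinyl C–O coupling.
- Hydroiodination of 11 with NaI in hot AcOH should give methyl (Z)-3-[2,4-bis(benzyloxy)phenyl]-3-iodoprop-2-enoate F4.
- An Ullmann-type coupling of F4 with 6 (CuI, N,N-dimethylglycine, Cs2CO3, dioxane, 80 °C) should then give 12 with retention of the double-bond geometry.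

**Step 10.**
- What may go wrong: the Grignard reagent may add at C4 or C2 of the pyranone, helped by magnesium chelation between the C4 oxygen and the 5-benzyloxy group. Enolisation of the methyl ketone may also leave the conversion incomplete.
- Fallback: it sets out from 15 and comes back at 16. It avoids a hard carbon nucleophile.
- Wittig methylenation (Ph3PCH3Br, KOt-Bu, THF, 0 °C), which does not olefinate vinylogous esters, should give 5,7-bis(benzyloxy)-2-[2,4-bis(benzyloxy)phenyl]-6-(3-methylbut-3-en-1-yl)chromen-4-one F5.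
- Mukaiyama hydration of the 1,1-disubstituted alkene (Co(acac)2, PhSiH3, O2, THF, rt, reductive work-up) should then install the tertiary hydroxyl with Markovnikov orientation to give 16.

**Further compounds**
F1 | step 9 | 4-[2,6-bis(benzyloxy)-4-hydroxy-3-iodophenyl]butan-2-one | CC(=O)CCc1c(OCc2ccccc2)cc(O)c(I)c1OCc1ccccc1
F2 | step 9 | 2,4-bis(benzyloxy)-1-ethynylbenzene | C#Cc1ccc(OCc2ccccc2)cc1OCc1ccccc1
F3 | step 9 | 1-[2,4-bis(benzyloxy)-6-hydroxy-3-(3-oxobutyl)phenyl]-3-[2,4-bis(benzyloxy)phenyl]prop-2-yn-1-one | CC(=O)CCc1c(OCc2ccccc2)cc(O)c(C(=O)C#Cc2ccc(OCc3ccccc3)cc2OCc2ccccc2)c1OCc1ccccc1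
F4 | step 7 | methyl (Z)-3-[2,4-bis(benzyloxy)phenyl]-3-iodoprop-2-enoate | COC(=O)/C=C(\I)c1ccc(OCc2ccccc2)cc1OCc1ccccc1
F5 | step 10 | 5,7-bis(benzyloxy)-2-[2,4-bis(benzyloxy)phenyl]-6-(3-methylbut-3-en-1-yl)chromen-4-one | C=C(C)CCc1c(OCc2ccccc2)cc2oc(-c3ccc(OCc4ccccc4)cc3OCc3ccccc3)cc(=O)c2c1OCc1ccccc1
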